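## Structural features

Locants used for every compound: C1 (OAc), C2=C3(CH3), C4 (OH), C5, C6=C7(CH3), C8, C9 (OBz), C10 (i-Pr). The target is one ten-membered carbocycle, a cyclodeca-2,6-diene whose two trisubstituted, methyl-bearing alkenes are both Z and are linked through C4–C5, so C2–C7 is a cis,cis-1,5-diene. Three of the four stereocentres are contiguous: C1 (S, acetate), C10 (R, isopropyl) and C9 (S, benzoate) form a 1,3-anti diol diester, with the isopropyl group anti to O1 and syn to O9 in the zigzag sense. The fourth, C4 (R), is an isolated allylic carbinol on the far side of C2=C3. The three oxygens are in three different states (acetate, benzoate, free hydroxyl). The esters can migrate (O1 to O9 through a six-membered and O1 to O4 through a seven-membered transition state across the Z alkene), O1 and O4 are allylic, the C4 carbinol sits on a 1,5-diene (oxy-Cope array), and in any ketone precursor C10 is epimerisable and C8 is both α and allylic. The real difficulty is the medium ring itself (direct closure is opposed by entropy and transannular strain), the Z geometry of two trisubstituted alkenes, and a stereotriad on a conformationally mobile ring. The key step uses two facts: C1–C8, with both alkenes and both methyls, are exactly the carbons of 1,5-dimethylcycloocta-1,5-diene, and C9–C10 with its isopropyl group is a two-carbon insert between C1 and C8 bearing oxygen on C1 and C9, which is the retron of a retro-aldol opening of a cyclobutanone fused across C1–C8.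

## Logic of the disconnections

22 to 21 to 20: the O4–Si bond is put back and the O9–benzoyl bond is cut. From step 5 onward O4 is the only oxygen on silicon, and O9 is the only free hydroxyl of 20, so the three oxygens never need to be told apart by reagent selectivity. The gain is a mono-acetate with one free alcohol. The forward steps must acylate a hindered carbinol faster than the acetyl group can migrate, and remove silicon without base.

20 to 19: the C9–H bond and the O1–acetyl bond are cut together. In 19 the C1 hydroxyl can hand a hydride to C9 and keep the acetyl group in the same event, which sets C9 anti to O1 and differentiates O1 from O9. One stereocentre and one protecting-group operation disappear. The forward step needs internal hydride transfer to outrun retro-aldol of the β-hydroxy ketone and must leave C10 alone.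

19 to 18: the C1–H bond is cut. In 18, C10 lies between two carbonyls and is stereolabile, so C1 and C10 can be set together by a catalyst-controlled reduction with dynamic kinetic resolution. Two stereocentres are removed and only C4 remains. The forward step must reduce the alkenyl ketone C1 and not C9, by 1,2- and not 1,4-addition, and the matched C10 epimer must be the one wanted.

18 to 16 (key): no bond is cut; C1–C8 is reconnected. The ten-membered ring becomes an eight-membered ring with a fused four-membered ring, so the medium-ring problem and the alkene-geometry problem vanish together. The forward scission must break C1–C8 and not C1–C10, and must leave the C4 silyl ether and the position of C6=C7 untouched.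

16 to 15 to 12 + 13: chlorine is added at C10, then C8–C9 and C1–C10 are cut. These are the two bonds a ketene forms with a silyl enol ether, and the chlorine makes the ketene reactive enough for a hindered, trisubstituted enol ether. C9, C10 and the isopropyl group leave as one acid chloride. The cycloaddition must take place at the C1=C8 double bond of a triene, and the chlorine must then be removed without loss of either silyl ether.

12 to 10: the O1–Si bond is cut. This requires enolisation of 10 toward C8 only.

10 to 9 to 6: the C1 carbonyl is traced back, by 1,3-transposition, to a tertiary C3 carbinol next to C1=C2, and that to the C2–C3 epoxide by re-forming the C2–O bond. Oxygen is thus walked from C3 to C1 with no regiochemical ambiguity, and C1 becomes a plain CH2. The nucleophile must open the epoxide at C2; the following elimination can only run toward C1 because C3 has no hydrogen.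

6 to 5 to 4: the O4–Si bond is cut and the epoxide oxygen removed. The free C4 hydroxyl is what picks C2=C3 over C6=C7.

4 to 3 to 2 to 1: the C4–H bond is cut (enantioselective ketone reduction), the oxidation level adjusted, and the C4–O bond cut (allylic oxidation). In C2-symmetric 1 there is only one kind of ring CH2 next to a methyl-bearing alkene carbon. The forward steps need mono-oxidation and a reduction in which the methylated alkenyl arm acts as the large group.

## Other disconnections considered

Alternative 1: Retrosynthetically C4 is joined to C9, which makes the ten-membered ring the periphery of a cis-fused bicyclo[4.4.0]decadiene with a ditertiary diol at the ring fusion, A2. In the forward sense Pb(OAc)4 would cleave the glycol of A2 to the C4,C9-diketone A1.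
- In favour: glycol cleavage is neutral and fast and involves no regiochemical choice, so as a mechanism it is the equal of, or better than, the retro-aldol. Both alkenes sit in cyclohexene rings before cleavage, so their Z geometry is as secure as in the chosen plan (equal). C1 and C10 would be set on a six-membered ring, which is a better setting for relative stereocontrol than a dynamic kinetic resolution on a ten-membered ring (better).
- Against: A1 has ketones at C4 and C9, so both carbinol centres would have to be set late by two reductions on the flexible ring and then differentiated as free hydroxyl and benzoate. A1 is a 1,6-diketone whose C5 and C8 positions are both α and allylic, which invites transannular aldol closure back to a decalin, and its C1 silyloxy group is β to the C9 ketone and could be eliminated. A2 itself is an unsymmetrical bicycle with a ring-fusion diol that has to be built from scratch.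
- Comparison: on structure it is equal for the alkenes, better for C1/C10 and worse for C4/C9. On step economy the chosen plan should be clearly shorter, because it buys eight ring carbons, both alkenes and both methyls in one compound.

Alternative 2: The C1–C10 bond is cut and O1 is tied to a methallyl carbon, giving the thirteen-membered diallyl ether A4. In the forward sense a lithium amide or n-BuLi at low temperature would make the C1 carbanion of A4, which would attack C10 in a [2,3]-Wittig shift to give the ten-membered alcohol A3 with a C10 isopropenyl group.
- In favour: the step makes a skeletal C–C bond and two stereocentres (C1, C10) at once, where the chosen key step makes none (better). The C4 and C9 oxygens would come from acyclic fragments made by reagent control, so no late ketone reduction at C9 is needed (better at C9). Like the chosen plan it avoids direct ten-ring closure by changing ring size (equal).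
- Against: both Z trisubstituted alkenes must be made stereoselectively in open-chain fragments (worse). A thirteen-membered ether has to be closed at high dilution. The methallyl CH2 is also an allylic α-oxy position, so lithiation must be steered to C1, and a [1,2]-shift competes. The relative configuration of C1 and C10, and their relation to C9, depends on the folding of a large ring and on the geometry of the C10 alkene. A3 would still need hydrogenation of the isopropenyl group in the presence of two ring alkenes (feasible with RhCl(PPh3)3, but an extra step), and three orthogonal oxygen protecting groups are needed.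
- Comparison: mechanistically richer, structurally less secure on alkene geometry, and expected to be several steps longer.

Alternative 3: C3 is joined to C9 and a leaving group is placed on C2, giving the cis-fused bicyclo[5.3.0]decene mesylate A6 with a tertiary C9 alcohol. In the forward sense a base (KOt-Bu) would make the C9 alkoxide, and Grob fragmentation would break C3–C9, form C9=O and Z C2=C3, and give the ten-membered ketone A5.
- In favour: the alkene geometry follows stereospecifically from the relative configuration of C2 and C3 (equal to the chosen plan, which inherits it from a ring). C1, C10 and C4 would be fixed before the medium ring exists, and A5 after removal of the PMB group is compound 19 of the chosen route, so the uncertain dynamic kinetic resolution is avoided (better). It is the same kind of event as the chosen key step, an alkoxide-driven scission of a ring-fusion bond (equal).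
- Against: A6 carries five contiguous stereocentres, including a quaternary C3 and a tertiary C9 carbinol, on a hydroazulene with a trisubstituted alkene, which is a long construction. A leaving group on a cyclopentane cannot be fully anti-periplanar to the ring-fusion bond, so elimination toward C1 or substitution may compete. The product is a β-alkoxy ketone under strongly basic conditions.
- Comparison: stereochemically the safest of the four, but with the poorest step economy; the chosen plan reaches its fragmentation substrate three steps after the eight-membered enone.

Key step: step 11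

Remarks on the chemistry, made before the steps:
- Commercial 1 is accompanied by its 1,6-dimethyl isomer; it is assumed to be removed by fractional distillation before step 1.
- 13 is taken as a catalogue compound; otherwise it is one step from 2-chloro-3-methylbutanoic acid and oxalyl chloride.
- A resolving epoxidation of 2 would save two steps, but cyclic Z-allylic alcohols are poor substrates for that kinetic resolution. C4 is therefore set by oxidation and Corey–Bakshi–Shibata reduction.
- Isopropylketene itself, an aldoketene, dimerises readily and is a weak partner for silyl enol ethers. The chloro ketene is used instead and the chlorine is removed with zinc, at the cost of one step.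
- 15, 16 and 17 are drawn as one cis-fused diastereomer; the ring-fusion face and the C10 configuration are expected to be mixtures, all of which converge in step 11.

## Route

Step 1
Reactants: 1 (1Z,5Z)-1,5-dimethylcycloocta-1,5-diene
Product: 2 (±)-(2Z,6Z)-2,6-dimethylcycloocta-2,6-dien-1-ol (hydroxyl on C4)
Conditions: SeO2 (0.3 equiv), t-BuOOH (1.5 equiv), CH2Cl2, 0 °C to rt; stopped near half conversion, 1 recycled
Reagents that add atoms: tert-butyl hydroperoxide, CC(C)(C)OO; selenium dioxide, O=[Se]=O (oxygen carrier)
Why: SeO2-catalysed allylic oxidation (ene reaction, then [2,3]-sigmatropic shift) goes to the ring CH2 on the more substituted alkene carbon, i.e. C4; the C2 symmetry of 1 makes C4 and C8 the same position, so a single mono-alcohol should form, and any ketone 3 from over-oxidation converges in step 2.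

Step 2
Reactants: 2 (±)-(2Z,6Z)-2,6-dimethylcycloocta-2,6-dien-1-ol
Product: 3 (2Z,6Z)-2,6-dimethylcycloocta-2,6-dien-1-one (carbonyl at C4)
Conditions: Dess–Martin periodinane, NaHCO3, CH2Cl2, 0 °C to rt
Reagents that add atoms: none
Why: Dess–Martin oxidation of a secondary allylic alcohol; the bicarbonate buffer should keep the β,γ-alkene C6=C7 from moving into conjugation.

Step 3
Reactants: 3 (2Z,6Z)-2,6-dimethylcycloocta-2,6-dien-1-one
Product: 4 (1R,2Z,6Z)-2,6-dimethylcycloocta-2,6-dien-1-ol (4R in target locants)
Conditions: (S)-2-methyl-CBS-oxazaborolidine (0.2 equiv), catecholborane, toluene, −78 °C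
Reagents that add atoms: none
Why: Corey–Bakshi–Shibata reduction: the α-methylated alkenyl arm (C3) is the large group and the C5 methylene the small one, so the (S)-catalyst should give the R carbinol that becomes C4 of the target; catecholborane does not hydroborate the alkenes at this temperature.

Step 4
Reactants: 4 (1R,2Z,6Z)-2,6-dimethylcycloocta-2,6-dien-1-ol
Product: 5 (1R,2R,8S,4Z)-1,5-dimethyl-9-oxabicyclo[6.1.0]non-4-en-2-ol (C2–C3 epoxide, oxygen syn to the C4 hydroxyl)
Conditions: VO(acac)2 (3 mol %), t-BuOOH (decane), CH2Cl2, 0 °C to rt
Reagents that add atoms: tert-butyl hydroperoxide, CC(C)(C)OO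
Why: Hydroxyl-directed vanadium-catalysed epoxidation: the vanadium alkoxide delivers oxygen only to the allylic alkene C2=C3 and, as with medium-ring cycloalkenols, to the face syn to the carbinol; the new centres C2 and C3 are erased in steps 6 and 7.

Step 5
Reactants: 5 (1R,2R,8S,4Z)-1,5-dimethyl-9-oxabicyclo[6.1.0]non-4-en-2-ol
Product: 6 O4-tert-butyldimethylsilyl ether of 5
Conditions: TBSCl, imidazole, DMF, rt
Reagents that add atoms: tert-butyldimethylsilyl chloride, CC(C)(C)[Si](C)(C)Cl
Why: Silylation of a secondary alcohol under basic, non-Lewis-acidic conditions that leave the epoxide closed.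

Step 6
Reactants: 6 O4-tert-butyldimethylsilyl ether of 5
Product: 9 (1S,8R,2Z,5Z)-8-(tert-butyldimethylsilyloxy)-1,5-dimethylcycloocta-2,5-dien-1-ol (tertiary C3 carbinol, C1=C2, C4 OTBS), via hydroxy selenide 7 (not isolated), via selenoxide 8 (not isolated)
Conditions: (PhSe)2, NaBH4, EtOH, reflux; then 30% H2O2, pyridine, CH2Cl2, 0 °C to rt
Reagents that add atoms: none
Why: Organoselenium isomerisation of an epoxide to an allylic alcohol: PhSe− opens the epoxide by SN2 attack at the secondary C2, and the selenoxide undergoes syn elimination, which can only run toward C1 because C3 has no hydrogen, giving the ring-enforced Z C1=C2 alkene and the tertiary C3 alcohol; pyridine suppresses epoxidation of C6=C7 by peroxyseleninic acid.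

Step 7
Reactants: 9 (1S,8R,2Z,5Z)-8-(tert-butyldimethylsilyloxy)-1,5-dimethylcycloocta-2,5-dien-1-ol
Product: 10 (4R,2Z,6Z)-4-(tert-butyldimethylsilyloxy)-3,7-dimethylcycloocta-2,6-dien-1-one
Conditions: C5H5NH[CrO3Cl] (pyridinium chlorochromate), 4 Å MS, CH2Cl2, rt
Reagents that add atoms: pyridinium chlorochromate, [O-][Cr](=O)(=O)Cl.c1cc[nH+]cc1 (carbonyl oxygen)
Why: Babler–Dauben oxidative transposition: the chromate ester of the tertiary allylic alcohol undergoes a [3,3] shift to C1 and is oxidised there, giving the enone with C2=C3 Z by ring constraint and C4 untouched.

Step 8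
Reactants: 10 (4R,2Z,6Z)-4-(tert-butyldimethylsilyloxy)-3,7-dimethylcycloocta-2,6-dien-1-one
Product: 12 trimethylsilyl dienol ether of 10 (C1(OSiMe3)=C8 beside C2=C3 and C6=C7; 4R), via lithium dienolate 11 (not isolated)
Conditions: LiN(i-Pr)2, THF, −78 °C; then Me3SiCl, Et3N, −78 to 0 °C; pentane, filtration, used at once
Reagents that add atoms: chlorotrimethylsilane, C[Si](C)(C)Cl
Why: Kinetic enolisation of an enone at the α′ carbon: C8–H is both α to the carbonyl and allylic to C6=C7, whereas the γ-hydrogen at C4 is tertiary and shielded by the silyl ether, so O-silylation should give the C1=C8 enol ether only; the product is a cycloocta-1,3,5-triene and is used cold and at once to forestall 6π electrocyclisation.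

Step 9
Reactants: 12 trimethylsilyl dienol ether of 10; 13 2-chloro-3-methylbutanoyl chloride (racemic)
Product: 15 cis-fused 10-chloro-4-(tert-butyldimethylsilyloxy)-3,7-dimethyl-10-(propan-2-yl)-1-(trimethylsilyloxy)bicyclo[6.2.0]deca-2,6-dien-9-one (bicyclic locants coincide with target locants), via chloro(isopropyl)ketene 14 (not isolated)
Conditions: Et3N (slow addition), hexane, rt to 40 °C
Reagents that add atoms: none
Why: Ketene–silyl enol ether [2+2] cycloaddition with a chloro(alkyl)ketene made by dehydrochlorination: the ketene carbonyl carbon bonds to the nucleophilic C8 and the substituted carbon to C1, suprafacially on the ring alkene, hence the cis ring fusion; the face of attack (drawn anti to the C4 silyloxy group) and C10 are mixtures of no consequence, since C1, C8 and C10 lose their configuration in steps 10 and 11.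

Step 10
Reactants: 15 cis-fused chloro cyclobutanone
Product: 16 cis-fused 4-(tert-butyldimethylsilyloxy)-3,7-dimethyl-10-(propan-2-yl)-1-(trimethylsilyloxy)bicyclo[6.2.0]deca-2,6-dien-9-one (OSiMe3 and H8 syn; isopropyl drawn exo; 4R)
Conditions: Zn dust, AcOH, i-PrOH–H2O, 0 °C
Reagents that add atoms: none
Why: Reductive dechlorination of an α-chloro ketone through its zinc enolate, the standard sequel to a halo-ketene cycloaddition; at 0 °C both silyl ethers should survive, and the C10 epimer mixture is used as such.

Step 11
Reactants: 16 cis-fused 3-silyloxycyclobutanone
Product: 18 (6R,4Z,8Z)-6-(tert-butyldimethylsilyloxy)-5,9-dimethyl-2-(propan-2-yl)cyclodeca-4,8-diene-1,3-dione (target locants: C1 and C9 ketones, C10 isopropyl stereolabile, C4 OTBS), via cyclobutanolate 17 (not isolated)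
Conditions: Bu4NF (1.1 equiv), AcOH (1.1 equiv), THF, −20 to 0 °C
Reagents that add atoms: none
Why: Fluoride takes the trimethylsilyl group off the tertiary C1 oxygen far faster than it attacks the secondary tert-butyldimethylsilyl ether at C4, and the resulting cyclobutanolate, which is the aldolate of the C9 ketone, undergoes strain-driven retro-aldol scission. Of the two bonds β to the carbonyl, C1–C8 should break in preference to C1–C10 because the electrons then flow into a C9–C8 enolate conjugated with C6=C7 (a dienolate), whereas C1–C10 cleavage would give an unconjugated, more hindered enolate carrying the isopropyl group; the ring-fusion bond is also the one that breaks in the parent cyclopentanone to cycloheptane-1,3-dione case. The closest known reaction type is the two-carbon ring expansion of cycloalkanone silyl enol ethers through ketene adducts and retro-aldol opening. No ring is closed: the ten-membered ring appears when the bond shared by the four- and eight-membered rings breaks, so both alkenes keep the Z geometry they had in the eight-membered ring. No stereocentre is made: C1 and C8 lose theirs, C10 becomes stereolabile between two carbonyls, and C4 is untouched. Acetic acid protonates the dienolate kinetically at C8, which keeps C6=C7 out of conjugation, and keeps the medium too weakly basic for transannular Michael addition or for attack on the C4 silyl ether.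

Step 12
Reactants: 18 ten-membered 1,9-dione
Product: 19 β-hydroxy ketone, C1 hydroxyl and C9 ketone, (1S,4R,10S) in target locants (10S here is spatially the 10R of the target)
Conditions: RuCl(p-cymene)[(R,R)-TsDPEN] (2 mol %), HCO2H–Et3N (5:2), CH2Cl2, rt
Reagents that add atoms: none
Why: Noyori–Ikariya asymmetric transfer hydrogenation with dynamic kinetic resolution: the bifunctional Ru–H/N–H catalyst prefers the π-bound alkenyl ketone C1 to the dialkyl ketone C9 and, with the (R,R)-ligand, should give 1S; C10 epimerises rapidly between the two carbonyls, and hydride delivery to the C1 face remote from the isopropyl group (as in the cis-selective reduction of 2-substituted cycloalkanones) should funnel the mixture to the epimer with hydroxyl and isopropyl on the same ring face.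

Step 13
Reactants: 19 β-hydroxy ketone
Product: 20 C1 acetate with free C9 hydroxyl and C4 OTBS, (1S,4R,9S,10R)
Conditions: SmI2 (0.3 equiv), MeCHO (8 equiv), THF, −10 °C
Reagents that add atoms: acetaldehyde, CC=O
Why: Evans–Tishchenko reduction: the C1 hydroxyl forms a hemiacetal with acetaldehyde on trivalent samarium and hands its hydride to C9 through a chair-like six-membered transition state, which sets C9–O anti to C1–O and leaves the acetyl group on O1 in the same event; C10 should not be touched under these non-basic conditions.

Step 14
Reactants: 20 C1 acetate, C9 alcohol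
Product: 21 C1 acetate, C9 benzoate, C4 OTBS, (1S,4R,9S,10R)
Conditions: BzCl, pyridine, DMAP (cat.), CH2Cl2, 0 °C
Reagents that add atoms: benzoyl chloride, O=C(Cl)c1ccccc1
Why: Acylation of the only free hydroxyl; DMAP and excess benzoyl chloride at low temperature should trap O9 faster than the acetyl group can migrate from O1.

Step 15
Reactants: 21 C1 acetate, C9 benzoate, C4 OTBS
Product: 22 (1S,4R,9S,10R,2Z,6Z)-1-acetoxy-9-benzoyloxy-3,7-dimethyl-10-(propan-2-yl)cyclodeca-2,6-dien-4-ol (target locants), CNP0125882.1
Conditions: HF·pyridine, pyridine, THF, 0 °C to rt
Reagents that add atoms: none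
Why: Fluoride cleavage of the secondary silyl ether under buffered, weakly acidic conditions, which avoid base-induced acyl migration to O4 or O9 and ester cleavage; no stereocentre is involved.

## Compound list

1 | (1Z,5Z)-1,5-dimethylcycloocta-1,5-diene | C/C1=C/CC/C(C)=C\CC1 | starting material
2 | (±)-(2Z,6Z)-2,6-dimethylcycloocta-2,6-dien-1-ol | C1/C=C(/C)C(O)C/C=C(/C)C1 | intermediate
3 | (2Z,6Z)-2,6-dimethylcycloocta-2,6-dien-1-one | O=C1C/C=C(/C)CC/C=C1/C | intermediate
4 | (1R,2Z,6Z)-2,6-dimethylcycloocta-2,6-dien-1-ol | C1/C=C(/C)[C@H](O)C/C=C(/C)C1 | intermediate
5 | (1R,2R,8S,4Z)-1,5-dimethyl-9-oxabicyclo[6.1.0]non-4-en-2-ol (syn epoxy alcohol) | C1[C@@H]2O[C@]2(C)[C@H](O)C/C=C(/C)C1 | intermediate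
6 | O4-tert-butyldimethylsilyl ether of 5 | C1[C@@H]2O[C@]2(C)[C@H](O[Si](C)(C)C(C)(C)C)C/C=C(/C)C1 | intermediate
7 | hydroxy selenide: C2 phenylselanyl (inverted), C3 tertiary hydroxyl, C4 OTBS | C1[C@@H]([Se]c2ccccc2)[C@](C)(O)[C@H](O[Si](C)(C)C(C)(C)C)C/C=C(/C)C1 | intermediate
8 | selenoxide of 7 (mixture at selenium) | C1[C@@H]([Se](=O)c2ccccc2)[C@](C)(O)[C@H](O[Si](C)(C)C(C)(C)C)C/C=C(/C)C1 | intermediate
9 | (1S,8R,2Z,5Z)-8-(tert-butyldimethylsilyloxy)-1,5-dimethylcycloocta-2,5-dien-1-ol | C1/C=C\[C@](C)(O)[C@H](O[Si](C)(C)C(C)(C)C)C/C=C1/C | intermediate
10 | (4R,2Z,6Z)-4-(tert-butyldimethylsilyloxy)-3,7-dimethylcycloocta-2,6-dien-1-one | O=C1/C=C(/C)[C@H](O[Si](C)(C)C(C)(C)C)C/C=C(/C)C1 | intermediate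
11 | lithium C1(O)=C8 dienolate of 10 | [Li+].C1/C=C(C)\C=C([O-])/C=C(C)\[C@@H]1O[Si](C)(C)C(C)(C)C | intermediate
12 | trimethylsilyl dienol ether of 10 (C1(OSiMe3)=C8, 4R) | C1/C=C(C)\C=C(O[Si](C)(C)C)/C=C(C)\[C@@H]1O[Si](C)(C)C(C)(C)C | intermediate
13 | 2-chloro-3-methylbutanoyl chloride (racemic) | CC(C)C(Cl)C(Cl)=O | starting material
14 | chloro(isopropyl)ketene (2-chloro-3-methylbut-1-en-1-one) | CC(C)C(Cl)=C=O | intermediate
15 | cis-fused 10-chloro-10-isopropyl 3-silyloxycyclobutanone (C10 mixture) | C[Si](C)(C)O[C@]12/C=C(/C)[C@H](O[Si](C)(C)C(C)(C)C)C/C=C(/C)[C@H]1C(=O)C2(Cl)C(C)C | intermediate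
16 | cis-fused 10-isopropyl 3-silyloxycyclobutanone (key-step precursor; exo epimer drawn) | C[Si](C)(C)O[C@]12/C=C(/C)[C@H](O[Si](C)(C)C(C)(C)C)C/C=C(/C)[C@H]1C(=O)[C@@H]2C(C)C | intermediate
17 | tetrabutylammonium C1 cyclobutanolate of 16 | CCCC[N+](CCCC)(CCCC)CCCC.[O-][C@]12/C=C(/C)[C@H](O[Si](C)(C)C(C)(C)C)C/C=C(/C)[C@H]1C(=O)[C@@H]2C(C)C | intermediate
18 | (6R,4Z,8Z)-6-(tert-butyldimethylsilyloxy)-5,9-dimethyl-2-(propan-2-yl)cyclodeca-4,8-diene-1,3-dione | CC(C)C1C(=O)/C=C(/C)[C@H](O[Si](C)(C)C(C)(C)C)C/C=C(/C)CC1=O | intermediate
19 | C1 hydroxy C9 ketone, (1S,4R,10S) in target locants | O[C@H]1/C=C(/C)[C@H](O[Si](C)(C)C(C)(C)C)C/C=C(/C)CC(=O)[C@H]1C(C)C | intermediate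
20 | C1 acetate, C9 alcohol, C4 OTBS, (1S,4R,9S,10R) | CC(=O)O[C@H]1/C=C(/C)[C@H](O[Si](C)(C)C(C)(C)C)C/C=C(/C)C[C@H](O)[C@H]1C(C)C | intermediate
21 | C1 acetate, C9 benzoate, C4 OTBS, (1S,4R,9S,10R) | CC(=O)O[C@H]1/C=C(/C)[C@H](O[Si](C)(C)C(C)(C)C)C/C=C(/C)C[C@H](OC(=O)c2ccccc2)[C@H]1C(C)C | intermediate
22 | (1S,4R,9S,10R,2Z,6Z)-1-acetoxy-9-benzoyloxy-3,7-dimethyl-10-(propan-2-yl)cyclodeca-2,6-dien-4-ol | CC(=O)O[C@H]1/C=C(/C)[C@H](O)C/C=C(/C)C[C@H](OC(=O)c2ccccc2)[C@H]1C(C)C | target

## Step count and least certain steps

Total step count: 15. Longest linear sequence: 15 steps (1 to 22); 13 enters at step 9 as bought.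

Step 11 (key step). The cyclobutanolate may cleave the C1–C10 bond instead of the ring-fusion bond, which would leave the eight-membered ring unexpanded. Fluoride may also start to remove the C4 silyl group. The dienolate may be protonated at C6, moving C6=C7 into conjugation, and the enolate may add across the ring to the enone. The causes are the small energy difference between the two retro-aldol modes and the basicity of fluoride. Fallback: from 16, the trimethylsilyl ether alone is methanolysed (pyridinium p-toluenesulfonate, MeOH, 0 °C) to the free cis-fused cyclobutanol F1. F1 is then opened without any free carbanion by acid-catalysed, enol-mode retro-aldol (AcOH, i-PrOH–H2O, 40 °C), in which the C8=C9 dienol conjugated with C6=C7 is the only low-energy enol. This returns to the route at 18.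

Step 12. Control at C10 may be poor, because the epimer matched to the catalyst in a flexible ten-membered ring need not be the one with hydroxyl and isopropyl on the same face. Conjugate reduction of the enone or slow reduction of an enolised dione may also intervene. Fallback: from 18, Luche reduction (NaBH4, CeCl3·7H2O, MeOH, −78 °C) gives the C1 carbinols without catalyst control. The C1 epimer, the (1R)-hydroxy ketone F2, is separated and returned to 18 by Dess–Martin oxidation. The (1S)-hydroxy ketone with the wrong C10 configuration F3 is equilibrated at C10, which is α to the C9 ketone, with Et3N in CH2Cl2 and re-separated. The fallback returns to the route at 19.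

Step 9. The hindered chloro ketene may dimerise faster than it adds, may add at C6=C7 or through the vinylogous position C6, or the zwitterion may collapse by silyl transfer to a C-acylated ketone. The cause is the crowded, cross-conjugated enol ether. Fallback: from 12, dichloroketene (Cl3CCOCl, Zn–Cu couple, Et2O), the least hindered and best precedented ketene for silyl enol ethers, should give the dichlorocyclobutanone F4. Zn/AcOH then gives the cyclobutanone with a C10 methylene F5. Its kinetic lithium enolate (LiN(i-Pr)2, THF, −78 °C) is condensed with acetaldehyde to the aldol F6, which is dehydrated with Burgess reagent to the 10-ethylidene cyclobutanone F7. Conjugate addition of Me2CuLi (Et2O, −78 °C, NH4Cl quench) completes the isopropyl group and returns to the route at 16.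

Step 13. Retro-aldol opening of the samarium aldolate (C1–C10 cleavage) may compete, the ring may resist the chair-like arrangement needed for internal hydride transfer, and the acetate may migrate afterwards. Fallback: from 19, acetylation (Ac2O, pyridine, 0 °C) gives the β-acetoxy ketone F8. The C9 ketone is then reduced under reagent control with (R)-2-methyl-CBS-oxazaborolidine and catecholborane (toluene, −78 °C), with the branched C10 as the large group and the C8 methylene as the small one. This returns to the route at 20.

## Further compounds

F1 | step 11 | free cis-fused C1 cyclobutanol (desilylated 16) | O[C@]12/C=C(/C)[C@H](O[Si](C)(C)C(C)(C)C)C/C=C(/C)[C@H]1C(=O)[C@@H]2C(C)C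
F2 | step 12 | (1R)-hydroxy ketone, C1 epimer of 19 (C10 mixture) | O[C@@H]1/C=C(/C)[C@H](O[Si](C)(C)C(C)(C)C)C/C=C(/C)CC(=O)C1C(C)C
F3 | step 12 | (1S)-hydroxy ketone with the wrong C10 configuration, C10 epimer of 19 | O[C@H]1/C=C(/C)[C@H](O[Si](C)(C)C(C)(C)C)C/C=C(/C)CC(=O)[C@@H]1C(C)C
F4 | step 9 | cis-fused 10,10-dichloro 3-silyloxycyclobutanone | C[Si](C)(C)O[C@]12/C=C(/C)[C@H](O[Si](C)(C)C(C)(C)C)C/C=C(/C)[C@H]1C(=O)C2(Cl)Cl
F5 | step 9 | cis-fused 3-silyloxycyclobutanone with C10 methylene | C[Si](C)(C)O[C@]12/C=C(/C)[C@H](O[Si](C)(C)C(C)(C)C)C/C=C(/C)[C@H]1C(=O)C2
F6 | step 9 | 10-(1-hydroxyethyl) aldol (mixture at C10 and carbinol) | C[Si](C)(C)O[C@]12/C=C(/C)[C@H](O[Si](C)(C)C(C)(C)C)C/C=C(/C)[C@H]1C(=O)C2C(C)O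
F7 | step 9 | 10-ethylidene cyclobutanone (alkene mixture) | C[Si](C)(C)O[C@]12/C=C(/C)[C@H](O[Si](C)(C)C(C)(C)C)C/C=C(/C)[C@H]1C(=O)C2=CC
F8 | step 13 | C1 acetate of 19 (β-acetoxy ketone) | CC(=O)O[C@H]1/C=C(/C)[C@H](O[Si](C)(C)C(C)(C)C)C/C=C(/C)CC(=O)[C@H]1C(C)C
A1 | alternative 1 | ten-membered C4,C9-diketone with C1 triethylsilyl ether | CC[Si](CC)(CC)O[C@H]1/C=C(/C)C(=O)C/C=C(/C)CC(=O)[C@H]1C(C)C
A2 | alternative 1 | cis-fused bicyclo[4.4.0]decadiene C4,C9 ring-fusion diol | CC[Si](CC)(CC)O[C@H]1C=C(C)[C@@]2(O)CC=C(C)C[C@@]2(O)[C@H]1C(C)C
A3 | alternative 2 | ten-membered C1 alcohol with C10 isopropenyl, C4 OTBS, C9 OTES | O[C@H]1/C=C(/C)[C@H](O[Si](C)(C)C(C)(C)C)C/C=C(/C)C[C@H](O[Si](CC)(CC)CC)[C@H]1C(C)=C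
A4 | alternative 2 | thirteen-membered diallyl ether (E at the C10 alkene) | O1C/C=C(/C)[C@H](O[Si](C)(C)C(C)(C)C)C/C=C(/C)C[C@H](O[Si](CC)(CC)CC)/C=C(\C)C1
A5 | alternative 3 | ten-membered C9 ketone with C1 PMB ether and C4 OTBS | COc1ccc(CO[C@H]2/C=C(/C)[C@H](O[Si](C)(C)C(C)(C)C)C/C=C(/C)CC(=O)[C@H]2C(C)C)cc1
A6 | alternative 3 | cis-fused bicyclo[5.3.0]decene C2 mesylate with tertiary C9 alcohol | COc1ccc(CO[C@H]2[C@H](OS(C)(=O)=O)[C@]3(C)[C@H](O[Si](C)(C)C(C)(C)C)C/C=C(/C)C[C@]3(O)[C@H]2C(C)C)cc1
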